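4 questions are asked, and I carry one number through the last of them.

| setting | Thursday's | Monday's | Sunday's | Saturday's | Wednesday's |
|---|---|---|---|---|---|
| substrate | 0.250 M | 0.150 M | 0.250 M | 0.750 M | 0.250 M |
| partner | 0.300 M | 0.200 M | 0.450 M | 0.300 M | 0.300 M |
| free catalyst | 0.0130 M | 0.0130 M | 0.0130 M | 0.0130 M | 0.00520 M |
| time |  |  |  |  | 26 min |

| run | time / min | [substrate] / M |
|---|---|---|
| Thursday's run | 5.2 | 0.215 |
| Thursday's run | 10 | 0.185 |
| Thursday's run | 16 | 0.154 |
| Thursday's run | 21 | 0.124 |
| Thursday's run | 26 | 0.102 |
| Monday's run | 5.2 | 0.125 |
| Monday's run | 10 | 0.107 |
| Monday's run | 16 | 0.078 |
| Monday's run | 21 | 0.064 |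
| Monday's run | 26 | 0.047 |
| Sunday's run | 5.2 | 0.213 |
| Sunday's run | 10 | 0.189 |
| Sunday's run | 16 | 0.160 |
| Sunday's run | 21 | 0.132 |
| Sunday's run | 26 | 0.105 |
| Saturday's run | 5.2 | 0.718 |
| Saturday's run | 10 | 0.692 |
| Saturday's run | 16 | 0.658 |
| Saturday's run | 21 | 0.627 |
| Saturday's run | 26 | 0.611 |

(standard deviation of a reading: 0.004 M)

- Overall: substrate + partner -> product, with free catalyst as catalyst.
- Constant volume, constant temperature.
- What is held in complexes is read along with the free species.
- "The second partner" is partner.
- An order is taken over about fifteen percent of the charge, up and down.

1. the power of [partner] that the first rate follows, about the charge of the Thursday's run; measure it at two percent of substrate made into product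
2. the power of [substrate] that the first rate follows, about the charge of the Thursday's run; measure it at two percent of substrate made into product (one fixed amount of product, the same in the runs compared)
3. the Monday's run starts with 0.100 M less of substrate and of partner than the Thursday's run, and with no product. Compared where both hold the same amount of substrate, once fifteen percent of what the Monday's run was charged with has turned into product, is the Monday's run faster, slower or alike (within a tenth)?
4. substrate in the Wednesday's run at 26 min, as a share of the substrate charged

1. By 10 min, Thursday's run has lost 0.0650 M of substrate. By then Saturday's run, with more substrate, has lost 0.0580 M. Sunday's run, with more partner, has lost 0.0610 M. Each reading scatters by 0.004 M, so I read the early rate as nearly flat in both concentrations.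

2. Substrate is the limiting reagent in Wednesday's run, with 0.250 M against 0.300 M of partner. I define the reach as the share of that charge which Thursday's early rate, read from its loss by 10 min, turns in 26 min: 67.6 %.

3. Wednesday's charge differs from Thursday's in free catalyst, at a ratio of 0.400. The share left is one minus the reach times the factor by which the rate falls.

4. The earlier runs all carry 0.0130 M, so they do not give that factor. At the first power of catalyst the share left is 73.0 %, and at the second power it is 89.2 %. I commit to that span.

5. Now I turn the question round. Wednesday's run keeps more than my upper share only if the rate falls by more than a factor of 0.160, which is a catalyst power above 2.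

6. Monday's run and Thursday's run both have partner in excess by 0.0500 M. At equal substrate they therefore hold equal partner. Thursday's run has already used 0.100 M of substrate at the point where Monday's run starts, so product or catalyst lost on the way could part the two runs. I assume that neither acts, and I expect them alike.

7. The forecast gives a partner power of 0.05 and a substrate power of 0.25. It calls Monday's run slower, which differs from my view, and puts Wednesday's share at 74 %, between 68 % and 79 %. On catalyst it notes: “No run tests catalyst order”.

8. The simulation gives a partner power of 0.10 and a substrate power of 0.27. Monday's run is alike, with a rate ratio of 1.0. Wednesday's share is 95.5 %.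

    free catalyst + substrate ⇌ catalyst-substrate complex, settled at all times (8.630 M⁻¹)
    free catalyst + partner ⇌ catalyst-reagent complex, settled at all times (8.760 M⁻¹)
    catalyst-substrate complex + catalyst-reagent complex → product + 2 free catalyst (339.6 M⁻¹ min⁻¹)
    free catalyst + impurity → spent catalyst

Wednesday's run keeps 95.5 % because the impurity takes 0.00243 M of free catalyst at once. The product step joins two complexes, so I square the ratio of catalyst left, Wednesday's over Thursday's, which is 0.262. The reach times that square gives 4.64 % turned, and the flask turned 4.50 %. With the impurity taken out of Wednesday's run, the ratio becomes 0.492. The reach then leaves 83.6 %, and that flask stands at 84.3 %.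

The runs stem from a simulated flask for substances that don't exist; scatter was added.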